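**Retrosynthetic overview**
1. Pestallic acid O (23) ⇐ one fluoride step that removes two silyl ethers and the 2-(trimethylsilyl)ethyl ester of enone 22.
2. 22 ⇐ hydroxyl-directed epoxidation and base-induced epoxide opening of cyclohex-3-enone 20 (puts C4–OH cis to C5–OH, creates the dienone).
3. 20 ⇐ one-carbon ring expansion of cyclopentenone 11: the diazo carbon of 19, carrying the whole C2 side chain, is inserted between C=O and the ring alkene carbon by a 1,2-shift.
4. 11 ⇐ cross-metathesis, silylation and Morita–Baylis–Hillman hydroxymethylation of (4R,5S)-5 ⇐ kinetic resolution ⇐ Piancatelli rearrangement of furyl carbinol 3; 19 ⇐ (R)-propylene oxide, butenyl Grignard, acrolein.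
5. Ring order: furan → cyclopentenone (step 2) → cyclohexenone (step 12).

Assumption: in step 3 (R)-benzotetramisole acylates the (4S,5R)-alcohol faster (by analogy with cyclic allylic alcohols, where the alkene side binds the catalyst); if the sense is the opposite, the (S)-catalyst is used.

**Route**

Step 1
Reactants: 1 furfural; 2 allylmagnesium bromide
Product: 3 rac-1-(furan-2-yl)but-3-en-1-ol
Conditions: Et2O, 0 °C; H2O work-up
Reagents that add atoms: none
Why: Grignard 1,2-addition to the aldehyde; the carbinol centre is ionised in step 2, so its configuration does not matter.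

Step 2
Reactants: 3 rac-1-(furan-2-yl)but-3-en-1-ol
Product: 4 rac-trans-4-hydroxy-5-(prop-2-en-1-yl)cyclopent-2-en-1-one
Conditions: Dy(OTf)3 (10 mol%), t-BuOH/H2O (5:1), 80 °C
Reagents that add atoms: water, O
Why: Piancatelli rearrangement (ionisation of the furyl carbinol, addition of water, ring opening and conrotatory closure of the hydroxypentadienyl cation) gives the 4-hydroxy-5-substituted cyclopentenone only as the trans isomer, which fixes the relative configuration of the later C5–OH and C6 side chain.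

Step 3
Reactants: 4 rac-trans-4-hydroxy-5-(prop-2-en-1-yl)cyclopent-2-en-1-one
Product: 5 (4R,5S)-4-hydroxy-5-(prop-2-en-1-yl)cyclopent-2-en-1-one
Conditions: (R)-benzotetramisole (2 mol%), isobutyric anhydride (0.6 equiv), EtN(CHMe2)2, CHCl3, 0 °C, to about 55% conversion; chromatography
Reagents that add atoms: none
Why: Acylative kinetic resolution of a cyclic secondary allylic alcohol with a chiral isothiourea acyl-transfer catalyst esterifies the (4S,5R)-enantiomer and leaves (4R,5S)-5, which sets the absolute configuration of the ring.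

Step 4
Reactants: 5 (4R,5S)-4-hydroxy-5-(prop-2-en-1-yl)cyclopent-2-en-1-one; 6 formaldehyde
Product: 7 (4R,5S)-4-hydroxy-2-(hydroxymethyl)-5-(prop-2-en-1-yl)cyclopent-2-en-1-one
Conditions: aq. HCHO (37%), imidazole, THF/H2O, rt
Reagents that add atoms: none
Why: Morita–Baylis–Hillman reaction of the β-unsubstituted cyclopentenone puts the hydroxymethyl carbon on the α-carbon under mild conditions that leave both stereocentres untouched.

Step 5
Reactants: 7 (4R,5S)-4-hydroxy-2-(hydroxymethyl)-5-(prop-2-en-1-yl)cyclopent-2-en-1-one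
Product: 8 (4R,5S)-2-{[(tert-butyldimethylsilyl)oxy]methyl}-4-hydroxy-5-(prop-2-en-1-yl)cyclopent-2-en-1-one
Conditions: TBSCl (1.05 equiv), imidazole, CH2Cl2, −20 °C
Reagents that add atoms: tert-butyldimethylsilyl chloride, CC(C)(C)[Si](C)(C)Cl
Why: Selective silylation of the primary allylic alcohol over the hindered secondary one keeps the ring hydroxyl free for steps 12 and 13.

Step 6
Reactants: 9 methacryloyl chloride
Product: 10 2-(trimethylsilyl)ethyl methacrylate
Conditions: Me3SiCH2CH2OH, Et3N, DMAP (cat.), CH2Cl2, 0 °C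
Reagents that add atoms: 2-(trimethylsilyl)ethanol, C[Si](C)(C)CCO
Why: Acylation of the alcohol by the acid chloride (esterification) gives a methacrylate whose ester is later cleaved by fluoride.

Step 7
Reactants: 8 (4R,5S)-2-{[(tert-butyldimethylsilyl)oxy]methyl}-4-hydroxy-5-(prop-2-en-1-yl)cyclopent-2-en-1-one; 10 2-(trimethylsilyl)ethyl methacrylate
Product: 11 cyclopentenone with the complete (E)-enoate side chain
Conditions: 10 (5 equiv), second-generation Hoveyda–Grubbs catalyst RuCl2(SIMes)(=CH-C6H4-2-OCHMe2) (5 mol%), CH2Cl2, 40 °C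
Reagents that add atoms: none
Why: Olefin cross-metathesis of the terminal allyl group with the methacrylate gives the trisubstituted E-enoate under thermodynamic control, while the electron-poor ring enone alkene does not react.

Step 8
Reactants: 12 (R)-propylene oxide; 13 but-3-enylmagnesium bromide
Product: 14 (2R)-hept-6-en-2-ol
Conditions: CuI (10 mol%), THF, −30 → 0 °C; H2O work-up
Reagents that add atoms: none
Why: Copper-catalysed Grignard opening of the epoxide at the unsubstituted carbon leaves the stereocentre untouched, so the R configuration comes from the epoxide.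

Step 9
Reactants: 14 (2R)-hept-6-en-2-ol
Product: 15 tert-butyl{[(2R)-hept-6-en-2-yl]oxy}dimethylsilane
Conditions: TBSCl, imidazole, DMF, rt
Reagents that add atoms: tert-butyldimethylsilyl chloride, CC(C)(C)[Si](C)(C)Cl
Why: Silyl protection keeps the alcohol out of the diazo and Lewis acid chemistry of step 12.

Step 10
Reactants: 15 tert-butyl{[(2R)-hept-6-en-2-yl]oxy}dimethylsilane; 16 acrolein
Product: 17 (2E,7R)-7-[(tert-butyldimethylsilyl)oxy]oct-2-enal
Conditions: 16 (3 equiv), second-generation Hoveyda–Grubbs catalyst RuCl2(SIMes)(=CH-C6H4-2-OCHMe2) (3 mol%), CH2Cl2, 40 °C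
Reagents that add atoms: none
Why: Cross-metathesis of a terminal alkene with acrolein gives the E-enal selectively.

Step 11
Reactants: 17 (2E,7R)-7-[(tert-butyldimethylsilyl)oxy]oct-2-enal
Product: 18 N-sulfonylhydrazone of 17
Conditions: 2-(CF3)C6H4SO2NHNH2, THF, 0 °C → rt
Reagents that add atoms: 2-(trifluoromethyl)benzenesulfonohydrazide, NNS(=O)(=O)c1ccccc1C(F)(F)F
Why: Condensation gives a sulfonylhydrazone that releases its diazo compound with base well below room temperature (Bamford–Stevens type).

Step 12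
Reactants: 11 cyclopentenone with the complete (E)-enoate side chain; 18 N-sulfonylhydrazone of 17
Product: 20 (2RS,5R,6S)-2-alkenyl-5-hydroxycyclohex-3-en-1-one, via alkenyldiazomethane 19 (not isolated)
Conditions: (a) 18, NaH, CH2Cl2, −40 → −20 °C; (b) cold solution of 19 added to 11 + AlMe3 (1.1 equiv), CH2Cl2, −78 → −40 °C; H2O work-up; used crude
Reagents that add atoms: none
Why: Proposed new method: AlMe3 turns the free C4 hydroxyl of 11 into an aluminium alkoxide that chelates and activates the C1 carbonyl, the nucleophilic carbon of alkenyldiazomethane 19 adds 1,2, and loss of N2 from the resulting β-aluminoxy allyl diazonium (allyl-cation-like, so the π-rich ring alkenyl carbon C2 shifts in preference to the oxygen-deactivated, chelate-held sp3 carbon C5) inserts the side-chain-bearing carbon between C1 and C2 as a Tiffeneau–Demjanov-type 1,2-shift, enlarging the five- to the six-membered ring with both existing stereocentres untouched and the new C2 centre formed as an inconsequential mixture; the closest known reaction is the organoaluminium- or Sc(OTf)3-promoted homologation of saturated cyclic ketones with alkyl- and aryldiazomethanes, which has not been shown with an alkenyldiazomethane, with a cyclopentenone, or with alkenyl-selective migration under hydroxyl-anchored activation.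

Step 13
Reactants: 20 (2RS,5R,6S)-2-alkenyl-5-hydroxycyclohex-3-en-1-one
Product: 22 (4R,5S,6S)-4,5-dihydroxycyclohex-2-en-1-one with both silyl ethers and the ester in place, via syn-epoxy ketone 21 (not isolated)
Conditions: VO(acac)2 (5 mol%), t-BuOOH, CH2Cl2, 0 °C; then Et3N, 0 °C → rt
Reagents that add atoms: tert-butyl hydroperoxide, CC(C)(C)OO
Why: Hydroxyl-directed epoxidation delivers oxygen to the C3=C4 alkene on the face of the C5 hydroxyl, and Et3N then opens the β,γ-epoxy ketone by E1cB elimination through the doubly activated C2–H, which sets C4–OH cis to C5–OH, erases the C2 centre and creates the dienone.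

Step 14
Reactants: 22 (4R,5S,6S)-4,5-dihydroxycyclohex-2-en-1-one with both silyl ethers and the ester in place
Product: 23 pestallic acid O
Conditions: TBAF, AcOH (1:1, 4 equiv), THF, 0 °C → rt
Reagents that add atoms: none
Why: Fluoride-induced desilylation cleaves both silyl ethers and fragments the 2-(trimethylsilyl)ethyl ester by β-elimination in one buffered operation that does not touch the stereocentres.

**Compound list**
1 | furfural (furan-2-carbaldehyde) | O=Cc1ccco1 | starting material
2 | allylmagnesium bromide (C3H5MgBr) | C=CC[Mg]Br | starting material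
3 | rac-1-(furan-2-yl)but-3-en-1-ol | C=CCC(O)c1ccco1 | intermediate
4 | rac-(4R,5S)-4-hydroxy-5-(prop-2-en-1-yl)cyclopent-2-en-1-one (trans racemate; the 4R,5S enantiomer is drawn) | O=C1C=C[C@@H](O)[C@@H]1CC=C | intermediate
5 | (4R,5S)-4-hydroxy-5-(prop-2-en-1-yl)cyclopent-2-en-1-one | O=C1C=C[C@@H](O)[C@@H]1CC=C | intermediate
6 | formaldehyde | C=O | starting material
7 | (4R,5S)-4-hydroxy-2-(hydroxymethyl)-5-(prop-2-en-1-yl)cyclopent-2-en-1-one | O=C1C(CO)=C[C@@H](O)[C@@H]1CC=C | intermediate
8 | (4R,5S)-2-{[(tert-butyldimethylsilyl)oxy]methyl}-4-hydroxy-5-(prop-2-en-1-yl)cyclopent-2-en-1-one | O=C1C(CO[Si](C)(C)C(C)(C)C)=C[C@@H](O)[C@@H]1CC=C | intermediate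
9 | methacryloyl chloride | C=C(C)C(=O)Cl | starting material
10 | 2-(trimethylsilyl)ethyl 2-methylprop-2-enoate | C=C(C)C(=O)OCC[Si](C)(C)C | intermediate
11 | 2-(trimethylsilyl)ethyl (2E)-4-[(1S,5R)-3-{[(tert-butyldimethylsilyl)oxy]methyl}-5-hydroxy-2-oxocyclopent-3-en-1-yl]-2-methylbut-2-enoate | O=C1C(CO[Si](C)(C)C(C)(C)C)=C[C@@H](O)[C@@H]1C/C=C(\C)C(=O)OCC[Si](C)(C)C | intermediate
12 | (R)-propylene oxide [(2R)-2-methyloxirane] | C[C@@H]1CO1 | starting material
13 | but-3-enylmagnesium bromide (C4H7MgBr) | C=CCC[Mg]Br | starting material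
14 | (2R)-hept-6-en-2-ol | C=CCCC[C@@H](C)O | intermediate
15 | tert-butyl{[(2R)-hept-6-en-2-yl]oxy}dimethylsilane | C=CCCC[C@@H](C)O[Si](C)(C)C(C)(C)C | intermediate
16 | acrolein (prop-2-enal) | C=CC=O | starting material
17 | (2E,7R)-7-[(tert-butyldimethylsilyl)oxy]oct-2-enal | O=C/C=C/CCC[C@@H](C)O[Si](C)(C)C(C)(C)C | intermediate
18 | N'-{(1E,2E,7R)-7-[(tert-butyldimethylsilyl)oxy]oct-2-en-1-ylidene}-2-(trifluoromethyl)benzenesulfonohydrazide | O=S(=O)(N/N=C/C=C/CCC[C@@H](C)O[Si](C)(C)C(C)(C)C)c1ccccc1C(F)(F)F | intermediate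
19 | tert-butyl{[(2R,6E)-8-diazooct-6-en-2-yl]oxy}dimethylsilane (not isolated) | [N-]=[N+]=C/C=C/CCC[C@@H](C)O[Si](C)(C)C(C)(C)C | intermediate
20 | (2RS,5R,6S)-2-[(1E,6R)-6-(tert-butyldimethylsilyloxy)hept-1-enyl]-3-[(tert-butyldimethylsilyloxy)methyl]-5-hydroxy-6-[(2E)-3-{[2-(trimethylsilyl)ethoxy]carbonyl}but-2-enyl]cyclohex-3-en-1-one | O=C1C(/C=C/CCC[C@@H](C)O[Si](C)(C)C(C)(C)C)C(CO[Si](C)(C)C(C)(C)C)=C[C@@H](O)[C@@H]1C/C=C(\C)C(=O)OCC[Si](C)(C)C | intermediate
21 | 3,4-epoxide of 20 with the oxirane oxygen cis to the C5 hydroxyl (not isolated) | O=C1C(/C=C/CCC[C@@H](C)O[Si](C)(C)C(C)(C)C)[C@@]2(CO[Si](C)(C)C(C)(C)C)O[C@H]2[C@@H](O)[C@@H]1C/C=C(\C)C(=O)OCC[Si](C)(C)C | intermediate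
22 | (4R,5S,6S)-2-[(1E,6R)-6-(tert-butyldimethylsilyloxy)hept-1-enyl]-3-[(tert-butyldimethylsilyloxy)methyl]-4,5-dihydroxy-6-[(2E)-3-{[2-(trimethylsilyl)ethoxy]carbonyl}but-2-enyl]cyclohex-2-en-1-one (C5 geometry as in 20; its descriptor changes only through the priority rules) | O=C1C(/C=C/CCC[C@@H](C)O[Si](C)(C)C(C)(C)C)=C(CO[Si](C)(C)C(C)(C)C)[C@@H](O)[C@@H](O)[C@@H]1C/C=C(\C)C(=O)OCC[Si](C)(C)C | intermediate
23 | pestallic acid O, (2E)-4-[(1S,2S,3R)-2,3-dihydroxy-5-[(1E,6R)-6-hydroxyhept-1-en-1-yl]-4-(hydroxymethyl)-6-oxocyclohex-4-en-1-yl]-2-methylbut-2-enoic acid | C/C(=C\C[C@@H]1C(=O)C(/C=C/CCC[C@@H](C)O)=C(CO)[C@@H](O)[C@H]1O)C(=O)O | target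

**Step count and risks**

Total steps: 14. Longest linear sequence: 9 (steps 1, 2, 3, 4, 5, 7, 12, 13, 14).

Step 12 (the proposed new method) is the most likely to fail. The sp3 carbon C5 may shift instead of the alkenyl carbon C2, 19 may add to an electron-poor alkene or cyclise to a pyrazole, and 20 may slip into conjugation. The fallback uses known reactions, sets out from 17 and 11 and returns at 20. Luche reduction of 17 (NaBH4, CeCl3·7H2O, MeOH) gives (2E,7R)-7-[(tert-butyldimethylsilyl)oxy]oct-2-en-1-ol F1. Appel bromination (PPh3, CBr4) gives (2E,7R)-1-bromo-7-[(tert-butyldimethylsilyl)oxy]oct-2-ene F2. Tetrahydrothiophene converts it into the S-allyl tetrahydrothiophenium bromide F3. The ylide of F3 (LiN(SiMe3)2, 2.1 equiv, THF, −78 °C) adds to the ketone of 11 in a Corey–Chaykovsky epoxidation and gives the spiro vinyl epoxide F4. BF3·OEt2 at −78 °C then opens F4 at the allylic C–O bond, and a Meinwald-type semipinacol shift of the ring alkenyl carbon enlarges the ring to 20.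

Step 3 may give a low selectivity factor or the opposite sense, and it cannot exceed 50% yield. The fallback sets out from racemic 4 and returns at 5. Dess–Martin periodinane oxidises both enantiomers to the achiral 2-(prop-2-en-1-yl)cyclopent-4-ene-1,3-dione F5. Corey–Bakshi–Shibata reduction (the Me-CBS oxazaborolidine enantiomer that delivers the (4R)-alcohol, chosen by trial; catecholborane, toluene, −78 °C) reduces one of the two enantiotopic carbonyls with catalyst control of the carbinol centre. The neighbouring α-centre then equilibrates to the trans isomer (Et3N), which gives 5 without the 50% loss.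

Step 13 may fail because 20 can isomerise before it is epoxidised, or because the allylic alcohol is oxidised instead. The fallback sets out from 20 and returns at 22. A Schenck ene reaction with singlet oxygen (O2, tetraphenylporphyrin, visible light, CH2Cl2, −20 °C), steered by the C5 hydroxyl, removes the C2 hydrogen and gives the (4R,5S,6S)-4-hydroperoxy analogue of 22 F6 directly. PPh3 reduces F6 to 22.

**Further compounds**
F1 | step 12 | (2E,7R)-7-[(tert-butyldimethylsilyl)oxy]oct-2-en-1-ol | OC/C=C/CCC[C@@H](C)O[Si](C)(C)C(C)(C)C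
F2 | step 12 | (2E,7R)-1-bromo-7-[(tert-butyldimethylsilyl)oxy]oct-2-ene | BrC/C=C/CCC[C@@H](C)O[Si](C)(C)C(C)(C)C
F3 | step 12 | 1-{(2E,7R)-7-[(tert-butyldimethylsilyl)oxy]oct-2-en-1-yl}tetrahydrothiophenium bromide | [Br-].C(/C=C/CCC[C@@H](C)O[Si](C)(C)C(C)(C)C)[S+]1CCCC1
F4 | step 12 | spiro vinyl epoxide of 11 (1-oxaspiro[2.4]hept-4-ene; oxirane carbon bears the (1E,6R)-6-silyloxyhept-1-enyl group; epoxide centres as a mixture) | C1(/C=C/CCC[C@@H](C)O[Si](C)(C)C(C)(C)C)OC12C(CO[Si](C)(C)C(C)(C)C)=C[C@@H](O)[C@@H]2C/C=C(\C)C(=O)OCC[Si](C)(C)C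
F5 | step 3 | 2-(prop-2-en-1-yl)cyclopent-4-ene-1,3-dione | O=C1C=CC(=O)C1CC=C
F6 | step 13 | (4R,5S,6S)-4-hydroperoxy analogue of 22 | O=C1C(/C=C/CCC[C@@H](C)O[Si](C)(C)C(C)(C)C)=C(CO[Si](C)(C)C(C)(C)C)[C@@H](OO)[C@@H](O)[C@@H]1C/C=C(\C)C(=O)OCC[Si](C)(C)C
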